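**Plan**
1. Numbering (cembrane): carbocycle C1–C14; the lactone sits on C1/C14 (C15=C17 methylene, C16 carbonyl); the oxane ring is O–C3–C2–C1–C14–C13; carbinols at C4 and C8; Z-C6=C7; methyls on C4, C8 and C12.
2. Feature used: C4 lies between the oxane carbon C3 and the allylic CH2 C5 of the Z-C6=C7 alkene, and its oxygen is trans to the ring oxygen on C3. That is the pattern left when the C13 hydroxyl opens an E-3,4-epoxide, so C3=C4–C5–C6=C7 is a latent skipped diene and C4–C5 an alkenyl–allyl bond.
3. Cuts, in retro order: C4–CH3 (methyl addition to a 4-ketone); C3–O (transannular epoxide opening); C4–C5 (ring closure from a terminal alkyne C3≡C4 and a Z-allylic carbonate at C5); C1–C14 with the lactone C–O (zinc allylation). This leaves an East aldehyde (C5–C14, from (S)-citronellal) and a West bromide (C1–C4, C15–C17).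
4. Forward order of rings: temporary butenolide (fixes 6Z) → α-methylene lactone → 14-membered carbocycle → oxane.
5. Stereochemistry: C12 from (S)-citronellal; C8 by Sharpless epoxidation; C13 by organocatalytic oxyamination; C14/C1 by Felkin–Anh, syn-selective allylation; C3 by Shi epoxidation then SN2 inversion; C4 by chelation-controlled methyl addition; 3E by syn hydrozirconation.

Key step: step 13

Remark: in step 9 the imidazolidinone is assumed to follow its usual enamine-face model, the (2R,5R) catalyst giving the 2R oxyaminated aldehyde; if the sense were opposite, its antipode would be used.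

Step 1
Reactants: 1 (S)-citronellal
Product: 2 (6S)-8,8-dimethoxy-2,6-dimethyloct-2-ene
Conditions: HC(OMe)3, MeOH, NH4NO3 (cat.), rt
Reagents that add atoms: trimethyl orthoformate COC(OC)OC
Why: Acetalisation with the orthoformate as water scavenger should mask the aldehyde under ammonium-salt catalysis mild enough to avoid the carbonyl-ene cyclisation of citronellal, and the C12 stereocentre of the chiral-pool aldehyde is untouched.

Step 2
Reactants: 2 (6S)-8,8-dimethoxy-2,6-dimethyloct-2-ene
Product: 3 (2E,6S)-8,8-dimethoxy-2,6-dimethyloct-2-en-1-ol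
Conditions: SeO2 (cat.), t-BuOOH, CH2Cl2, 0 °C to rt
Reagents that add atoms: tert-butyl hydroperoxide CC(C)(C)OO
Why: Selenium dioxide-catalysed allylic oxidation (ene reaction, then [2,3]-sigmatropic shift) should hydroxylate only the methyl group trans to the chain, which gives the E-allylic alcohol and differentiates the two methyls on C8.

Step 3
Reactants: 3 (2E,6S)-8,8-dimethoxy-2,6-dimethyloct-2-en-1-ol
Product: 4 [(2S,3S)-3-[(3S)-5,5-dimethoxy-3-methylpentyl]-2-methyloxiran-2-yl]methanol
Conditions: Ti(OiPr)4 (cat.), L-(+)-diethyl tartrate (cat.), t-BuOOH, 4 Å sieves, CH2Cl2, −20 °C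
Reagents that add atoms: tert-butyl hydroperoxide CC(C)(C)OO
Why: Sharpless asymmetric epoxidation of the E-2-methyl allylic alcohol with the natural tartrate should deliver oxygen to the face that gives the (2S,3S)-epoxide, so the C8 stereocentre is set by reagent control.

Step 4
Reactants: 4 [(2S,3S)-3-[(3S)-5,5-dimethoxy-3-methylpentyl]-2-methyloxiran-2-yl]methanol
Product: 5 (2R,6S)-8,8-dimethoxy-2,6-dimethyloctane-1,2-diol
Conditions: LiAlH4, THF, 0 °C to rt
Reagents that add atoms: none
Why: Hydride opening of the trisubstituted epoxide (SN2) should occur at the less substituted carbon C9, which leaves the C8–O bond and its configuration intact and gives the tertiary carbinol.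

Step 5
Reactants: 5 (2R,6S)-8,8-dimethoxy-2,6-dimethyloctane-1,2-diol
Product: 7 (5R)-5-[(3S)-5,5-dimethoxy-3-methylpentyl]-5-methylfuran-2(5H)-one, via hydroxy aldehyde 6 (not isolated)
Conditions: IBX, EtOAc, 75 °C; filtration; then Ph3P=C=C=O, toluene, 90 °C
Reagents that add atoms: (triphenylphosphoranylidene)ketene O=C=C=P(c1ccccc1)(c1ccccc1)c1ccccc1
Why: IBX should oxidise only the primary hydroxyl without glycol cleavage, after which the ketenylidene phosphorane is acylated by the tertiary hydroxyl and closes by intramolecular Wittig olefination, so the C6=C7 bond is formed cis inside the butenolide ring.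

Step 6
Reactants: 7 (5R)-5-[(3S)-5,5-dimethoxy-3-methylpentyl]-5-methylfuran-2(5H)-one
Product: 8 (2Z,4R,8S)-10,10-dimethoxy-4,8-dimethyldec-2-ene-1,4-diol
Conditions: i-Bu2AlH (excess), CH2Cl2, −78 °C to rt
Reagents that add atoms: none
Why: 1,2-Reduction of the unsaturated lactone through the lactol should give the ene-1,4-diol with the cis geometry inherited from the ring.

Step 7
Reactants: 8 (2Z,4R,8S)-10,10-dimethoxy-4,8-dimethyldec-2-ene-1,4-diol
Product: 9 (2Z,4R,8S)-4-hydroxy-10,10-dimethoxy-4,8-dimethyldec-2-en-1-yl methyl carbonate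
Conditions: ClCO2Me, pyridine, CH2Cl2, −20 °C
Reagents that add atoms: methyl chloroformate COC(=O)Cl
Why: Chemoselective acylation of the primary allylic hydroxyl over the hindered tertiary one should install the leaving group for the later π-allyl chemistry.

Step 8
Reactants: 9 (2Z,4R,8S)-4-hydroxy-10,10-dimethoxy-4,8-dimethyldec-2-en-1-yl methyl carbonate
Product: 11 (2Z,4R,8S)-4,8-dimethyl-10-oxo-4-[(triethylsilyl)oxy]dec-2-en-1-yl methyl carbonate, via lutidinium salt 10 (not isolated)
Conditions: Et3SiOTf, 2,6-lutidine, CH2Cl2, −78 to 0 °C; then H2O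
Reagents that add atoms: triethylsilyl trifluoromethanesulfonate CC[Si](CC)(CC)OS(=O)(=O)C(F)(F)F; water O
Why: The silyl triflate with 2,6-lutidine should silylate the tertiary hydroxyl and convert the dimethyl acetal, through its oxocarbenium ion, into a lutidinium N,O-acetal salt that water hydrolyses to the aldehyde, so protection and acid-free acetal cleavage happen in one operation.

Step 9
Reactants: 11 (2Z,4R,8S)-4,8-dimethyl-10-oxo-4-[(triethylsilyl)oxy]dec-2-en-1-yl methyl carbonate
Product: 12 (2Z,4R,8S,9R)-4,8-dimethyl-10-oxo-9-[(2,2,6,6-tetramethylpiperidin-1-yl)oxy]-4-[(triethylsilyl)oxy]dec-2-en-1-yl methyl carbonate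
Conditions: TEMPO, CuCl2·2H2O (cat.), (2R,5R)-5-benzyl-2-tert-butyl-3-methylimidazolidin-4-one trifluoroacetate (cat.), acetone, air, −10 °C
Reagents that add atoms: TEMPO CC1(C)CCCC(C)(C)N1[O]
Why: Organocatalytic enamine α-oxyamination (copper-assisted trapping of the chiral enamine by TEMPO) should introduce the C13 oxygen on the enamine face left open by the catalyst, which sets 13R by catalyst control and gives a configurationally stable, non-chelating α-aminoxy aldehyde.

Step 10
Reactants: 13 but-3-yn-1-ol; 14 methyl propiolate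
Product: 17 methyl 3-hydroxy-2-methylidenehex-5-ynoate (racemic), via but-3-ynal 15 (not isolated), via vinylalane 16 (not isolated)
Conditions: 13: Dess–Martin periodinane, CH2Cl2, 0 °C; 14: i-Bu2AlH, N-methylmorpholine N-oxide, THF, 0 °C; solutions combined, 0 °C to rt
Reagents that add atoms: none
Why: Dess–Martin oxidation should give the base-sensitive β,γ-alkynyl aldehyde, which is trapped at once under non-basic conditions by the α-aluminated acrylate from conjugate hydroalumination of the propiolate (vinylalumination, a Baylis–Hillman-type adduct synthesis), the racemic carbinol centre being erased in the next step.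

Step 11
Reactants: 17 methyl 3-hydroxy-2-methylidenehex-5-ynoate
Product: 18 methyl (2Z)-2-(bromomethyl)hex-2-en-5-ynoate
Conditions: N-bromosuccinimide, Me2S, CH2Cl2, 0 °C to rt
Reagents that add atoms: N-bromosuccinimide O=C1CCC(=O)N1Br
Why: Sulfonium activation of the allylic alcohol and SN2′ return of bromide (Corey–Kim-type allylic transposition) should give the trisubstituted enoate with the propargyl-bearing carbon cis to CH2Br.

Step 12
Reactants: 12 (2Z,4R,8S,9R)-4,8-dimethyl-10-oxo-9-[(2,2,6,6-tetramethylpiperidin-1-yl)oxy]-4-[(triethylsilyl)oxy]dec-2-en-1-yl methyl carbonate; 18 methyl (2Z)-2-(bromomethyl)hex-2-en-5-ynoate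
Product: 22 (2Z,4R,8S,9R)-9-hydroxy-4,8-dimethyl-9-[(2S,3R)-4-methylidene-5-oxo-3-(prop-2-yn-1-yl)oxolan-2-yl]-4-[(triethylsilyl)oxy]non-2-en-1-yl methyl carbonate, via allylzinc bromide 19 (not isolated), via hydroxy ester 20 (not isolated), via aminoxy lactone 21 (not isolated)
Conditions: Zn dust, THF–sat. aq. NH4Cl, 0 °C to rt; then AcOH, more Zn, 35 °C
Reagents that add atoms: none
Why: Zinc-mediated Barbier (Dreiding–Schmidt) allylation through the γ-carbon of the 2-(alkoxycarbonyl)allylzinc in a chair-like transition state should give the syn adduct (C1 relative to C14) on the Felkin–Anh face of the aldehyde (bulky aminoxy group anti to the nucleophile, hence 13,14-anti), after which acetic acid and the excess zinc close the cis-lactone and cleave the N–O bond.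

Step 13
Reactants: 22 (2Z,4R,8S,9R)-9-hydroxy-4,8-dimethyl-9-[(2S,3R)-4-methylidene-5-oxo-3-(prop-2-yn-1-yl)oxolan-2-yl]-4-[(triethylsilyl)oxy]non-2-en-1-yl methyl carbonate
Product: 24 (1R,3E,6Z,8R,12S,13R,14S)-13-hydroxy-8-[(triethylsilyl)oxy]-18-norcembra-3,6,15(17)-trien-16,14-olide, via alkenylzirconocene 23 (not isolated)
Conditions: Cp2Zr(H)Cl (2.2 equiv), THF, 0 °C to rt; then slow addition to Pd(PPh3)4 (cat.), THF, 45 °C, high dilution
Reagents that add atoms: none
Why: Proposed new method: Cp2Zr(H)Cl adds cis and anti-Markovnikov to the terminal alkyne (zirconium on C4, 3E fixed; one equivalent is used up by the C13 hydroxyl), zerovalent palladium ionises the primary allylic carbonate with loss of CO2 to a π-allyl complex, the methoxide passes to the oxophilic zirconium as the alkenyl group moves to palladium, and reductive elimination joins C4 to the allyl terminus C5. The closest known reaction type is the intermolecular palladium-catalysed coupling of alkenylzirconocenes (and alkenylalanes) with allylic halides, acetates and carbonates to skipped dienes, which keeps the geometry of both partners, together with large-ring closures by alkenyl cross-coupling of tin and boron reagents; what is new is the use of the zirconium variant to close a ring. One ring is closed, the 14-membered carbocycle, by reductive elimination on palladium between the alkenyl carbon and the terminal allyl carbon, an end-to-end macrocyclisation run under slow addition and high dilution. No stereocentre is formed; the stereo-elements are the two double bonds, 3E coming from the syn hydrometalation and 6Z being kept because syn–anti exchange of the allyl complex would need a σ-bond from palladium to C7, which is neopentyl-like beside the fully substituted C8. The step needs the hydride to choose the alkyne over the lactone methylene, the carbonate and the cis-alkene (terminal alkynes are its fastest substrates, so the reagent is titrated in at 0 °C), and the coupling to choose C5 over C7 (steric bias from C8 and its silyl ether).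

Step 14
Reactants: 24 (1R,3E,6Z,8R,12S,13R,14S)-13-hydroxy-8-[(triethylsilyl)oxy]-18-norcembra-3,6,15(17)-trien-16,14-olide
Product: 26 (1R,3R,4S,6Z,8R,12S,13R,14S)-3,13-epoxy-4-hydroxy-8-[(triethylsilyl)oxy]-18-norcembra-6,15(17)-dien-16,14-olide, via epoxide 25 (not isolated)
Conditions: 1,2:4,5-di-O-isopropylidene-β-L-erythro-2,3-hexodiulo-2,6-pyranose (cat.), KHSO5 (as 2KHSO5·KHSO4·K2SO4), K2CO3, Bu4NHSO4, MeCN–CH2(OMe)2–aq. Na2B4O7, 0 °C; then camphorsulfonic acid (cat.), CH2Cl2, 0 °C
Reagents that add atoms: potassium peroxymonosulfate [K+].[O-]S(=O)(=O)OO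
Why: Shi epoxidation with the L-series ketone should select the unhindered E-C3=C4 bond over the cis-alkene beside the quaternary C8 and over the electron-poor lactone methylene and give the (3S,4S)-epoxide, which the C13 hydroxyl then opens across the ring at C3 in an acid-catalysed 6-exo-tet SN2 process with inversion, setting 3R and the 2,6-cis oxane.

Step 15
Reactants: 26 (1R,3R,4S,6Z,8R,12S,13R,14S)-3,13-epoxy-4-hydroxy-8-[(triethylsilyl)oxy]-18-norcembra-6,15(17)-dien-16,14-olide
Product: 27 (1R,3R,6Z,8R,12S,13R,14S)-3,13-epoxy-4-oxo-8-[(triethylsilyl)oxy]-18-norcembra-6,15(17)-dien-16,14-olide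
Conditions: Dess–Martin periodinane, NaHCO3, CH2Cl2, 0 °C to rt
Reagents that add atoms: none
Why: Dess–Martin oxidation of the only free, secondary hydroxyl should give the α-alkoxy ketone under buffered, non-basic conditions that leave the β,γ-double bond out of conjugation.

Step 16
Reactants: 27 (1R,3R,6Z,8R,12S,13R,14S)-3,13-epoxy-4-oxo-8-[(triethylsilyl)oxy]-18-norcembra-6,15(17)-dien-16,14-olide
Product: 28 (1R,3R,4S,6Z,8R,12S,13R,14S)-3,13-epoxy-4-hydroxy-8-[(triethylsilyl)oxy]cembra-6,15(17)-dien-16,14-olide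
Conditions: MeMgBr, CH2Cl2–Et2O, −78 °C
Reagents that add atoms: methylmagnesium bromide C[Mg]Br
Why: Chelation-controlled Grignard addition (Cram chelate of magnesium between the ketone oxygen and the oxane oxygen in a weakly coordinating solvent) should bring the methyl group in from the side of the C3 hydrogen and set 4S, the chelate-activated ketone reacting at −78 °C in preference to the lactone.

Step 17
Reactants: 28 (1R,3R,4S,6Z,8R,12S,13R,14S)-3,13-epoxy-4-hydroxy-8-[(triethylsilyl)oxy]cembra-6,15(17)-dien-16,14-olide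
Product: 29 (1R,3R,4S,6Z,8R,12S,13R,14S)-3,13-epoxy-4,8-dihydroxycembra-6,15(17)-dien-16,14-olide (CNP0146755.1)
Conditions: HF·pyridine, pyridine, THF, 0 °C to rt
Reagents that add atoms: none
Why: Buffered fluoride desilylation should free the tertiary allylic alcohol without ionising it.

**Compound list**
1 | (S)-citronellal, (3S)-3,7-dimethyloct-6-enal | O=CC[C@@H](C)CCC=C(C)C | starting material
2 | (6S)-8,8-dimethoxy-2,6-dimethyloct-2-ene | COC(OC)C[C@@H](C)CCC=C(C)C | intermediate
3 | (2E,6S)-8,8-dimethoxy-2,6-dimethyloct-2-en-1-ol | COC(OC)C[C@@H](C)CC/C=C(\C)CO | intermediate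
4 | [(2S,3S)-3-[(3S)-5,5-dimethoxy-3-methylpentyl]-2-methyloxiran-2-yl]methanol | COC(OC)C[C@@H](C)CC[C@@H]1O[C@@]1(C)CO | intermediate
5 | (2R,6S)-8,8-dimethoxy-2,6-dimethyloctane-1,2-diol | COC(OC)C[C@@H](C)CCC[C@@](C)(O)CO | intermediate
6 | (2R,6S)-2-hydroxy-8,8-dimethoxy-2,6-dimethyloctanal | COC(OC)C[C@@H](C)CCC[C@@](C)(O)C=O | intermediate
7 | (5R)-5-[(3S)-5,5-dimethoxy-3-methylpentyl]-5-methylfuran-2(5H)-one | COC(OC)C[C@@H](C)CCC[C@@]1(C)OC(=O)C=C1 | intermediate
8 | (2Z,4R,8S)-10,10-dimethoxy-4,8-dimethyldec-2-ene-1,4-diol | COC(OC)C[C@@H](C)CCC[C@@](C)(O)/C=C\CO | intermediate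
9 | (2Z,4R,8S)-4-hydroxy-10,10-dimethoxy-4,8-dimethyldec-2-en-1-yl methyl carbonate | COC(OC)C[C@@H](C)CCC[C@@](C)(O)/C=C\COC(=O)OC | intermediate
10 | 1-[(3S,7R,8Z)-1-methoxy-10-[(methoxycarbonyl)oxy]-3,7-dimethyl-7-[(triethylsilyl)oxy]dec-8-en-1-yl]-2,6-dimethylpyridinium triflate (both C1 epimers) | COC(C[C@@H](C)CCC[C@@](C)(O[Si](CC)(CC)CC)/C=C\COC(=O)OC)[n+]1c(C)cccc1C.[O-]S(=O)(=O)C(F)(F)F | intermediate
11 | (2Z,4R,8S)-4,8-dimethyl-10-oxo-4-[(triethylsilyl)oxy]dec-2-en-1-yl methyl carbonate | O=CC[C@@H](C)CCC[C@@](C)(O[Si](CC)(CC)CC)/C=C\COC(=O)OC | intermediate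
12 | (2Z,4R,8S,9R)-4,8-dimethyl-10-oxo-9-[(2,2,6,6-tetramethylpiperidin-1-yl)oxy]-4-[(triethylsilyl)oxy]dec-2-en-1-yl methyl carbonate | O=C[C@H](ON1C(C)(C)CCCC1(C)C)[C@@H](C)CCC[C@@](C)(O[Si](CC)(CC)CC)/C=C\COC(=O)OC | intermediate
13 | but-3-yn-1-ol | C#CCCO | starting material
14 | methyl propiolate (methyl prop-2-ynoate) | C#CC(=O)OC | starting material
15 | but-3-ynal | C#CCC=O | intermediate
16 | methyl 2-[bis(2-methylpropyl)alumanyl]prop-2-enoate | C=C(C(=O)OC)[Al](CC(C)C)CC(C)C | intermediate
17 | methyl 3-hydroxy-2-methylidenehex-5-ynoate (racemic) | C#CCC(O)C(=C)C(=O)OC | intermediate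
18 | methyl (2Z)-2-(bromomethyl)hex-2-en-5-ynoate | C#CC/C=C(\CBr)C(=O)OC | intermediate
19 | bromo[(2Z)-2-(methoxycarbonyl)hex-2-en-5-yn-1-yl]zinc | C#CC/C=C(\C[Zn]Br)C(=O)OC | intermediate
20 | methyl (3R,4S,5R,6S,10R,11Z)-4-hydroxy-13-[(methoxycarbonyl)oxy]-6,10-dimethyl-2-methylidene-3-(prop-2-yn-1-yl)-5-[(2,2,6,6-tetramethylpiperidin-1-yl)oxy]-10-[(triethylsilyl)oxy]tridec-11-enoate | C=C(C(=O)OC)[C@@H](CC#C)[C@H](O)[C@H](ON1C(C)(C)CCCC1(C)C)[C@@H](C)CCC[C@@](C)(O[Si](CC)(CC)CC)/C=C\COC(=O)OC | intermediate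
21 | (2Z,4R,8S,9R)-4,8-dimethyl-9-[(2S,3R)-4-methylidene-5-oxo-3-(prop-2-yn-1-yl)oxolan-2-yl]-9-[(2,2,6,6-tetramethylpiperidin-1-yl)oxy]-4-[(triethylsilyl)oxy]non-2-en-1-yl methyl carbonate | C=C1C(=O)O[C@H]([C@H](ON2C(C)(C)CCCC2(C)C)[C@@H](C)CCC[C@@](C)(O[Si](CC)(CC)CC)/C=C\COC(=O)OC)[C@@H]1CC#C | intermediate
22 | (2Z,4R,8S,9R)-9-hydroxy-4,8-dimethyl-9-[(2S,3R)-4-methylidene-5-oxo-3-(prop-2-yn-1-yl)oxolan-2-yl]-4-[(triethylsilyl)oxy]non-2-en-1-yl methyl carbonate | C=C1C(=O)O[C@H]([C@H](O)[C@@H](C)CCC[C@@](C)(O[Si](CC)(CC)CC)/C=C\COC(=O)OC)[C@@H]1CC#C | intermediate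
23 | (3E)-alkenylzirconocene chloride from 22 (Cp2ZrCl on C4; C13 oxygen bound to a second Cp2ZrCl unit) | C=C1C(=O)O[C@H]([C@H](O[Zr](Cl)(C2C=CC=C2)C2C=CC=C2)[C@@H](C)CCC[C@@](C)(O[Si](CC)(CC)CC)/C=C\COC(=O)OC)[C@@H]1C/C=C/[Zr](Cl)(C1C=CC=C1)C1C=CC=C1 | intermediate
24 | (1R,3E,6Z,8R,12S,13R,14S)-13-hydroxy-8-[(triethylsilyl)oxy]-18-norcembra-3,6,15(17)-trien-16,14-olide | C=C1C(=O)O[C@@H]2[C@H](O)[C@@H](C)CCC[C@@](C)(O[Si](CC)(CC)CC)/C=C\C/C=C/C[C@H]12 | intermediate
25 | (1R,3S,4S,6Z,8R,12S,13R,14S)-3,4-epoxy-13-hydroxy-8-[(triethylsilyl)oxy]-18-norcembra-6,15(17)-dien-16,14-olide | C=C1C(=O)O[C@@H]2[C@H](O)[C@@H](C)CCC[C@@](C)(O[Si](CC)(CC)CC)/C=C\C[C@@H]3O[C@H]3C[C@H]12 | intermediate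
26 | (1R,3R,4S,6Z,8R,12S,13R,14S)-3,13-epoxy-4-hydroxy-8-[(triethylsilyl)oxy]-18-norcembra-6,15(17)-dien-16,14-olide | C=C1C(=O)O[C@@H]2[C@@H]3O[C@H](C[C@H]12)[C@@H](O)C/C=C\[C@](C)(O[Si](CC)(CC)CC)CCC[C@@H]3C | intermediate
27 | (1R,3R,6Z,8R,12S,13R,14S)-3,13-epoxy-4-oxo-8-[(triethylsilyl)oxy]-18-norcembra-6,15(17)-dien-16,14-olide | C=C1C(=O)O[C@@H]2[C@@H]3O[C@H](C[C@H]12)C(=O)C/C=C\[C@](C)(O[Si](CC)(CC)CC)CCC[C@@H]3C | intermediate
28 | (1R,3R,4S,6Z,8R,12S,13R,14S)-3,13-epoxy-4-hydroxy-8-[(triethylsilyl)oxy]cembra-6,15(17)-dien-16,14-olide | C=C1C(=O)O[C@@H]2[C@@H]3O[C@H](C[C@H]12)[C@@](C)(O)C/C=C\[C@](C)(O[Si](CC)(CC)CC)CCC[C@@H]3C | intermediate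
29 | (1R,3R,4S,6Z,8R,12S,13R,14S)-3,13-epoxy-4,8-dihydroxycembra-6,15(17)-dien-16,14-olide (CNP0146755.1) | C=C1C(=O)O[C@@H]2[C@@H]3O[C@H](C[C@H]12)[C@@](C)(O)C/C=C\[C@](C)(O)CCC[C@@H]3C | target

**Count and risks**
Total: 17 steps. Longest linear sequence: 15 steps (steps 1–9 and 12–17); steps 10–11 make the West bromide.

Steps most likely to fail:

Step 13. The hydride may transfer to the conjugated lactone methylene or the carbonate in competition with hydrozirconation; transmetalation may be slow enough to allow isomerisation of the allyl complex (loss of 6Z) or oligomerisation. Fallback with known chemistry, from 22: the hydrometalation is separated from the ring closure. Dicyclohexylborane-catalysed hydroboration with pinacolborane, which is selective for alkynes, should give the isolable (E)-alkenyl pinacol boronate F1. A Suzuki–Miyaura ring closure onto the allylic carbonate (Pd(PPh3)4, THF, 50 °C, high dilution, no added base because the methoxide released from the carbonate activates boron) then returns to 24.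

Step 14. Facial selectivity of the epoxidation may be poor if the catalyst works against the conformational bias of the macrocycle, and the cis-alkene may be over-oxidised. Fallback, from 24: reagent control is replaced by thermodynamic control. Buffered m-chloroperbenzoic acid epoxidises the same alkene and acid closes the ether. The material that has cyclised from the other face, the 3,4-epimeric alcohol F2, is oxidised (Dess–Martin periodinane) to the 3-epi ketone F3. DBU then equilibrates C3, which is α to the ketone, toward the 2,6-cis (diequatorial) oxane, assumed to be the more stable, and the route is rejoined at 27.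

Step 12. Facial selectivity at the aldehyde may be lost if zinc chelation by the aminoxy group competes with the Felkin–Anh mode, and the syn preference may erode through E/Z equilibration of the allylzinc. Fallback, from 18: the bromide is converted into the pinacol allylboronate F4 (B2pin2, Pd2(dba)3, toluene; substitution at the primary carbon with the alkene geometry kept). Thermal allylboration of 12 (toluene, 60 °C) goes through a closed six-membered transition state in which boron cannot chelate, and the cis arrangement of CH2B and the propargyl-bearing carbon is transferred into the syn adduct. Aqueous work-up gives hydroxy ester 20, which is carried to 22 by the acetic acid and zinc treatment of step 12.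

**Further compounds**
F1 | step 13 | (2Z,4R,8S,9R)-9-hydroxy-4,8-dimethyl-9-[(2S,3R)-4-methylidene-5-oxo-3-[(2E)-3-(4,4,5,5-tetramethyl-1,3,2-dioxaborolan-2-yl)prop-2-en-1-yl]oxolan-2-yl]-4-[(triethylsilyl)oxy]non-2-en-1-yl methyl carbonate | C=C1C(=O)O[C@H]([C@H](O)[C@@H](C)CCC[C@@](C)(O[Si](CC)(CC)CC)/C=C\COC(=O)OC)[C@@H]1C/C=C/B1OC(C)(C)C(C)(C)O1
F2 | step 14 | (1R,3S,4R,6Z,8R,12S,13R,14S)-3,13-epoxy-4-hydroxy-8-[(triethylsilyl)oxy]-18-norcembra-6,15(17)-dien-16,14-olide | C=C1C(=O)O[C@@H]2[C@@H]3O[C@@H](C[C@H]12)[C@H](O)C/C=C\[C@](C)(O[Si](CC)(CC)CC)CCC[C@@H]3C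
F3 | step 14 | (1R,3S,6Z,8R,12S,13R,14S)-3,13-epoxy-4-oxo-8-[(triethylsilyl)oxy]-18-norcembra-6,15(17)-dien-16,14-olide | C=C1C(=O)O[C@@H]2[C@@H]3O[C@@H](C[C@H]12)C(=O)C/C=C\[C@](C)(O[Si](CC)(CC)CC)CCC[C@@H]3C
F4 | step 12 | methyl (2E)-2-[(4,4,5,5-tetramethyl-1,3,2-dioxaborolan-2-yl)methyl]hex-2-en-5-ynoate | C#CC/C=C(\CB1OC(C)(C)C(C)(C)O1)C(=O)OC
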